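**Plan**

- Retrosynthesis: the two arm silyl ethers are cut first, then the O1–C2 bond together with C2–H of the tetrahydrofuran (reductive etherification of a γ-hydroxy aryl ketone), then C2–aryl (aryllithium plus γ-lactone), C5–aryl (acid chloride plus aryl Grignard) and C3–C4 (imide enolate plus lactate triflate). Each arm is cut at the aryl ether C–O bond (Mitsunobu) and at the carbinol–aryl bond (Weinreb ketone synthesis).
- Forward: two enantiomeric arm-bearing aryl bromides are made from (S)- and (R)-lactate. A (2S,3S)-2,3-dimethylsuccinate half ester is made from a third lactate unit. Aryl B is attached, the ketone is reduced and the chain is held as a temporary γ-lactone. Aryl A opens the lactone, and the tetrahydrofuran, the only non-aromatic ring, is closed last.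
- Stereochemistry: the ether carbons of both arms and ring carbon C3 come from lactic acid by SN2 inversion. The arm carbinols come from Felkin–Anh reduction, C4 from the Evans auxiliary, C5 from Corey–Bakshi–Shibata reduction, and C2 from the ring substituents in the key step.
- Enabling feature: the 4-alkoxy-3-methoxyphenyl ring on C2 stabilises the five-membered oxocarbenium ion O1=C2, and the cis pair C4-methyl/C5-aryl on the ring leaves only one face of C2 open to hydride.
- Helpers that are removed again: the oxazolidinone, the γ-lactone ring, the ketone oxidation level at C2, and two silyl ethers.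

Key step: step 16

Abbreviations: aryl A = 4-{[(1R,2R)-1-(tert-butyldimethylsilyloxy)-1-(3,4-dimethoxyphenyl)propan-2-yl]oxy}-3-methoxyphenyl; aryl B = the same group with (1S,2S) configuration; ring atoms are O1, C2 (aryl A), C3, C4, C5 (aryl B).

Remark: compound 27 is drawn as the open γ-hydroxy ketone although it stands in ring–chain equilibrium with lactol 28 (both give the same cation); compounds 3, 15 and 16 are taken as commercial reagents.

**Route**

Step 1
Reactants: 1 ethyl (S)-lactate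
Product: 2 (S)-2-hydroxy-N-methoxy-N-methylpropanamide
Conditions: MeNHOMe·HCl, iPrMgCl, THF, −20 → 0 °C; aq. NH4Cl
Reagents that add atoms: N,O-dimethylhydroxylamine hydrochloride, CNOC.Cl
Why: Weinreb amidation of an ester by the chloromagnesium amide should leave the stereocenter untouched, because the α-oxygen is present as its magnesium alkoxide.

Step 2
Reactants: 2 (S)-2-hydroxy-N-methoxy-N-methylpropanamide; 3 3,4-dimethoxyphenylmagnesium bromide
Product: 4 (S)-1-(3,4-dimethoxyphenyl)-2-hydroxypropan-1-one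
Conditions: 3 (3 equiv), THF, 0 °C → rt; aq. NH4Cl
Reagents that add atoms: none
Why: Weinreb ketone synthesis, in which the chelated tetrahedral intermediate should stop over-addition and the alkoxide formed by the first equivalent should suppress enolisation, so the (S) centre is kept.

Step 3
Reactants: 4 (S)-1-(3,4-dimethoxyphenyl)-2-hydroxypropan-1-one; 5 4-bromo-2-methoxyphenol
Product: 6 (R)-2-(4-bromo-2-methoxyphenoxy)-1-(3,4-dimethoxyphenyl)propan-1-one
Conditions: PPh3, DIAD, toluene, 0 °C → rt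
Reagents that add atoms: none
Why: Mitsunobu etherification should displace the alkoxyphosphonium group by the phenol in an SN2 step with inversion, (S) → (R), under neutral conditions that spare the enolisable α-aryloxy ketone.

Step 4
Reactants: 6 (R)-2-(4-bromo-2-methoxyphenoxy)-1-(3,4-dimethoxyphenyl)propan-1-one
Product: 7 (1R,2R)-2-(4-bromo-2-methoxyphenoxy)-1-(3,4-dimethoxyphenyl)propan-1-ol
Conditions: Bu4NBH4, CH2Cl2/MeOH, −40 °C; aq. NH4Cl
Reagents that add atoms: none
Why: Felkin–Anh (polar) reduction with a non-coordinating cation should place the aryloxy group anti to the incoming hydride and give the threo (1R,2R) alcohol, the reaction type known for α-aryloxy propiophenones.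

Step 5
Reactants: 7 (1R,2R)-2-(4-bromo-2-methoxyphenoxy)-1-(3,4-dimethoxyphenyl)propan-1-ol
Product: 8 tert-butyl{[(1R,2R)-2-(4-bromo-2-methoxyphenoxy)-1-(3,4-dimethoxyphenyl)propyl]oxy}dimethylsilane
Conditions: tBuMe2SiOTf, 2,6-lutidine, CH2Cl2, 0 °C
Reagents that add atoms: tert-butyldimethylsilyl trifluoromethanesulfonate, CC(C)(C)[Si](C)(C)OS(=O)(=O)C(F)(F)F
Why: Silylation with a silyl triflate should protect the hindered benzylic alcohol for the aryl-metal stages that follow.

Step 6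
Reactants: 9 methyl (R)-lactate
Product: 10 (R)-2-hydroxy-N-methoxy-N-methylpropanamide
Conditions: MeNHOMe·HCl, iPrMgCl, THF, −20 → 0 °C; aq. NH4Cl
Reagents that add atoms: N,O-dimethylhydroxylamine hydrochloride, CNOC.Cl
Why: Weinreb amidation as in step 1, in the enantiomeric series.

Step 7
Reactants: 10 (R)-2-hydroxy-N-methoxy-N-methylpropanamide; 3 3,4-dimethoxyphenylmagnesium bromide
Product: 11 (R)-1-(3,4-dimethoxyphenyl)-2-hydroxypropan-1-one
Conditions: 3 (3 equiv), THF, 0 °C → rt; aq. NH4Cl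
Reagents that add atoms: none
Why: Weinreb ketone synthesis as in step 2, with retention of the (R) centre.

Step 8
Reactants: 11 (R)-1-(3,4-dimethoxyphenyl)-2-hydroxypropan-1-one; 5 4-bromo-2-methoxyphenol
Product: 12 (S)-2-(4-bromo-2-methoxyphenoxy)-1-(3,4-dimethoxyphenyl)propan-1-one
Conditions: PPh3, DIAD, toluene, 0 °C → rt
Reagents that add atoms: none
Why: Mitsunobu etherification with inversion, (R) → (S), as in step 3.

Step 9
Reactants: 12 (S)-2-(4-bromo-2-methoxyphenoxy)-1-(3,4-dimethoxyphenyl)propan-1-one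
Product: 13 (1S,2S)-2-(4-bromo-2-methoxyphenoxy)-1-(3,4-dimethoxyphenyl)propan-1-ol
Conditions: Bu4NBH4, CH2Cl2/MeOH, −40 °C; aq. NH4Cl
Reagents that add atoms: none
Why: Felkin–Anh (polar) reduction as in step 4 should give the threo (1S,2S) alcohol.

Step 10
Reactants: 13 (1S,2S)-2-(4-bromo-2-methoxyphenoxy)-1-(3,4-dimethoxyphenyl)propan-1-ol
Product: 14 tert-butyl{[(1S,2S)-2-(4-bromo-2-methoxyphenoxy)-1-(3,4-dimethoxyphenyl)propyl]oxy}dimethylsilane
Conditions: tBuMe2SiOTf, 2,6-lutidine, CH2Cl2, 0 °C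
Reagents that add atoms: tert-butyldimethylsilyl trifluoromethanesulfonate, CC(C)(C)[Si](C)(C)OS(=O)(=O)C(F)(F)F
Why: Silyl protection as in step 5.

Step 11
Reactants: 15 (R)-4-benzyl-3-propionyloxazolidin-2-one; 16 ethyl (S)-2-{[(trifluoromethyl)sulfonyl]oxy}propanoate
Product: 18 ethyl (2S,3S)-4-[(R)-4-benzyl-2-oxooxazolidin-3-yl]-2,3-dimethyl-4-oxobutanoate, via sodium enolate 17 (not isolated)
Conditions: NaN(SiMe3)2, THF, −78 °C; then 16, −78 → −30 °C
Reagents that add atoms: none
Why: Evans asymmetric alkylation with an α-triflyloxy ester (known for 2,3-disubstituted succinates): the benzyl group of the auxiliary should block one face of the chelated (Z)-enolate so that the enolate carbon (later C4) becomes (S), and SN2 displacement of triflate should invert the lactate carbon (later C3) to (S).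

Step 12
Reactants: 18 ethyl (2S,3S)-4-[(R)-4-benzyl-2-oxooxazolidin-3-yl]-2,3-dimethyl-4-oxobutanoate
Product: 20 (2S,3S)-4-ethoxy-2,3-dimethyl-4-oxobutanoic acid, via lithium peroxycarboxylate 19 (not isolated)
Conditions: LiOH, H2O2, THF/H2O, 0 °C; Na2SO3; 1 M HCl
Reagents that add atoms: hydrogen peroxide, OO
Why: Lithium hydroperoxide should cleave the exocyclic imide carbonyl selectively (auxiliary removal) and leave the ethyl ester and both methyl-bearing centres untouched.

Step 13
Reactants: 20 (2S,3S)-4-ethoxy-2,3-dimethyl-4-oxobutanoic acid; 14 tert-butyl{[(1S,2S)-2-(4-bromo-2-methoxyphenoxy)-1-(3,4-dimethoxyphenyl)propyl]oxy}dimethylsilane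
Product: 23 ethyl (2S,3S)-4-(aryl B)-2,3-dimethyl-4-oxobutanoate, via acid chloride 21 (not isolated), via aryl Grignard reagent 22 (not isolated)
Conditions: (a) 20, (COCl)2, DMF (cat.), CH2Cl2, 0 °C → rt; (b) 14, Mg, LiCl, THF, rt; (c) Fe(acac)3 (3 mol %), THF, −78 °C; aq. NH4Cl
Reagents that add atoms: none
Why: Fe(acac)3-catalysed acylation of a Grignard reagent by an acid chloride at −78 °C is a ketone synthesis that should tolerate the ethyl ester and the α-stereocenter, so only the C5–aryl bond forms.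

Step 14
Reactants: 23 ethyl (2S,3S)-4-(aryl B)-2,3-dimethyl-4-oxobutanoate
Product: 25 (3S,4S,5R)-5-(aryl B)-3,4-dimethyldihydrofuran-2(3H)-one, via hydroxy ester 24 (not isolated)
Conditions: (S)-1-methyl-3,3-diphenyltetrahydro-1H,3H-pyrrolo[1,2-c][1,3,2]oxazaborole (0.5 equiv), BH3·SMe2, THF, −20 °C; MeOH; then pyridinium p-toluenesulfonate (cat.), toluene, 40 °C
Reagents that add atoms: none
Why: Corey–Bakshi–Shibata reduction, with aryl as the large group, should deliver hydride under reagent control to give the (R) carbinol at C5 (against the Felkin preference of the neighbouring methyl centre), and the γ-hydroxy ester should then lactonise to the 4,5-cis lactone, which serves as temporary ring and mono-acylating agent.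

Step 15
Reactants: 8 tert-butyl{[(1R,2R)-2-(4-bromo-2-methoxyphenoxy)-1-(3,4-dimethoxyphenyl)propyl]oxy}dimethylsilane; 25 (3S,4S,5R)-5-(aryl B)-3,4-dimethyldihydrofuran-2(3H)-one
Product: 27 (2S,3S,4R)-1-(aryl A)-4-(aryl B)-4-hydroxy-2,3-dimethylbutan-1-one, via aryllithium 26 (not isolated)
Conditions: 8, tBuLi (2 equiv), THF, −78 °C; then 25, −78 °C; aq. NH4Cl
Reagents that add atoms: none
Why: Bromine–lithium exchange followed by addition of one aryllithium to a γ-lactone should stop at the lithium hemiketal at −78 °C and give the γ-hydroxy aryl ketone (lactol tautomer) with C3, C4 and C5 unchanged.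

Step 16
Reactants: 27 (2S,3S,4R)-1-(aryl A)-4-(aryl B)-4-hydroxy-2,3-dimethylbutan-1-one
Product: 30 (2S,3S,4S,5R)-2-(aryl A)-5-(aryl B)-3,4-dimethyltetrahydrofuran, via cyclic hemiketal 28 (not isolated), via oxocarbenium ion 29 (not isolated)
Conditions: Et3SiH (5 equiv), then BF3·OEt2 (2 equiv), CH2Cl2, −78 °C; NaHCO3 quench at −78 °C
Reagents that add atoms: none
Why: BF3·OEt2 should close the C5 hydroxyl onto the C2 aryl ketone (hemiketal 28) and ionise it to the 2-aryl oxocarbenium ion 29, stabilised by the 4-alkoxy-3-methoxyphenyl ring on C2, which Et3SiH then reduces. The closest known reaction type is the Lewis acid/silane reductive etherification of γ-hydroxy aryl ketones (reductive deoxygenation of 2-aryl lactols) used for 2,5-diaryl-3,4-dimethyltetrahydrofurans. The ring closes by 5-exo-trig attack of the C5 oxygen on the C2 carbonyl, followed by hydride transfer to C2 of the cyclic cation. The new stereocenter C2 is controlled by the ring itself: the C4 methyl and the C5 aryl group are cis and cover one face, so hydride should enter on the other face (inside attack on the envelope with both methyl groups pseudo-equatorial), which places aryl A trans to the C3 methyl and cis to aryl B, (2S). The step needs face selectivity at C2, no reopening of the C5–O bond (which would erase the cis C4/C5 relation) and no ionisation of the benzylic silyl ethers of the arms. These should be secured by −78 °C with excess silane present before the acid is added, so that reduction outruns reversible ring opening, and by the much easier ionisation of the tertiary, oxygen- and aryl-stabilised hemiketal compared with the secondary arm ethers, which carry an inductively withdrawing β-aryloxy group.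

Step 17
Reactants: 30 (2S,3S,4S,5R)-2-(aryl A)-5-(aryl B)-3,4-dimethyltetrahydrofuran
Product: 31 (2S,3S,4S,5R)-2-{4-[(1R,2R)-1-(3,4-dimethoxyphenyl)-1-hydroxypropan-2-yloxy]-3-methoxyphenyl}-5-{4-[(1S,2S)-1-(3,4-dimethoxyphenyl)-1-hydroxypropan-2-yloxy]-3-methoxyphenyl}-3,4-dimethyltetrahydrofuran (CNP0116650.17)
Conditions: Bu4NF, THF, 0 °C → rt
Reagents that add atoms: none
Why: Fluoride cleavage of the two secondary silyl ethers should free both arm alcohols without touching any stereocenter.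

**Compound list**

1 | ethyl (S)-lactate | C[C@H](O)C(=O)OCC | starting material
2 | (S)-2-hydroxy-N-methoxy-N-methylpropanamide | C[C@H](O)C(=O)N(C)OC | intermediate
3 | 3,4-dimethoxyphenylmagnesium bromide | COc1ccc([Mg]Br)cc1OC | starting material
4 | (S)-1-(3,4-dimethoxyphenyl)-2-hydroxypropan-1-one | C[C@H](O)C(=O)c1ccc(OC)c(OC)c1 | intermediate
5 | 4-bromo-2-methoxyphenol | COc1cc(Br)ccc1O | starting material
6 | (R)-2-(4-bromo-2-methoxyphenoxy)-1-(3,4-dimethoxyphenyl)propan-1-one | C[C@@H](Oc1ccc(Br)cc1OC)C(=O)c1ccc(OC)c(OC)c1 | intermediate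
7 | (1R,2R)-2-(4-bromo-2-methoxyphenoxy)-1-(3,4-dimethoxyphenyl)propan-1-ol | C[C@@H](Oc1ccc(Br)cc1OC)[C@H](O)c1ccc(OC)c(OC)c1 | intermediate
8 | tert-butyl{[(1R,2R)-2-(4-bromo-2-methoxyphenoxy)-1-(3,4-dimethoxyphenyl)propyl]oxy}dimethylsilane | C[C@@H](Oc1ccc(Br)cc1OC)[C@H](O[Si](C)(C)C(C)(C)C)c1ccc(OC)c(OC)c1 | intermediate
9 | methyl (R)-lactate | C[C@@H](O)C(=O)OC | starting material
10 | (R)-2-hydroxy-N-methoxy-N-methylpropanamide | C[C@@H](O)C(=O)N(C)OC | intermediate
11 | (R)-1-(3,4-dimethoxyphenyl)-2-hydroxypropan-1-one | C[C@@H](O)C(=O)c1ccc(OC)c(OC)c1 | intermediate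
12 | (S)-2-(4-bromo-2-methoxyphenoxy)-1-(3,4-dimethoxyphenyl)propan-1-one | C[C@H](Oc1ccc(Br)cc1OC)C(=O)c1ccc(OC)c(OC)c1 | intermediate
13 | (1S,2S)-2-(4-bromo-2-methoxyphenoxy)-1-(3,4-dimethoxyphenyl)propan-1-ol | C[C@H](Oc1ccc(Br)cc1OC)[C@@H](O)c1ccc(OC)c(OC)c1 | intermediate
14 | tert-butyl{[(1S,2S)-2-(4-bromo-2-methoxyphenoxy)-1-(3,4-dimethoxyphenyl)propyl]oxy}dimethylsilane | C[C@H](Oc1ccc(Br)cc1OC)[C@@H](O[Si](C)(C)C(C)(C)C)c1ccc(OC)c(OC)c1 | intermediate
15 | (R)-4-benzyl-3-propionyloxazolidin-2-one | CCC(=O)N1[C@H](Cc2ccccc2)COC1=O | starting material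
16 | ethyl (S)-2-{[(trifluoromethyl)sulfonyl]oxy}propanoate | C[C@H](OS(=O)(=O)C(F)(F)F)C(=O)OCC | starting material
17 | sodium (Z)-enolate of 15 | C/C=C(\[O-])N1[C@H](Cc2ccccc2)COC1=O.[Na+] | intermediate
18 | ethyl (2S,3S)-4-[(R)-4-benzyl-2-oxooxazolidin-3-yl]-2,3-dimethyl-4-oxobutanoate | CCOC(=O)[C@@H](C)[C@H](C)C(=O)N1[C@H](Cc2ccccc2)COC1=O | intermediate
19 | lithium (2S,3S)-4-ethoxy-2,3-dimethyl-4-oxobutaneperoxoate | CCOC(=O)[C@@H](C)[C@H](C)C(=O)O[O-].[Li+] | intermediate
20 | (2S,3S)-4-ethoxy-2,3-dimethyl-4-oxobutanoic acid | CCOC(=O)[C@@H](C)[C@H](C)C(=O)O | intermediate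
21 | ethyl (2S,3S)-4-chloro-2,3-dimethyl-4-oxobutanoate | CCOC(=O)[C@@H](C)[C@H](C)C(=O)Cl | intermediate
22 | (aryl B)magnesium bromide | C[C@H](Oc1ccc([Mg]Br)cc1OC)[C@@H](O[Si](C)(C)C(C)(C)C)c1ccc(OC)c(OC)c1 | intermediate
23 | ethyl (2S,3S)-4-(aryl B)-2,3-dimethyl-4-oxobutanoate | CCOC(=O)[C@@H](C)[C@H](C)C(=O)c1ccc(O[C@@H](C)[C@@H](O[Si](C)(C)C(C)(C)C)c2ccc(OC)c(OC)c2)c(OC)c1 | intermediate
24 | ethyl (2S,3S,4R)-4-(aryl B)-4-hydroxy-2,3-dimethylbutanoate | CCOC(=O)[C@@H](C)[C@H](C)[C@@H](O)c1ccc(O[C@@H](C)[C@@H](O[Si](C)(C)C(C)(C)C)c2ccc(OC)c(OC)c2)c(OC)c1 | intermediate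
25 | (3S,4S,5R)-5-(aryl B)-3,4-dimethyldihydrofuran-2(3H)-one | O=C1O[C@@H](c2ccc(O[C@@H](C)[C@@H](O[Si](C)(C)C(C)(C)C)c3ccc(OC)c(OC)c3)c(OC)c2)[C@@H](C)[C@@H]1C | intermediate
26 | (aryl A)lithium | C[C@@H](Oc1ccc([Li])cc1OC)[C@H](O[Si](C)(C)C(C)(C)C)c1ccc(OC)c(OC)c1 | intermediate
27 | (2S,3S,4R)-1-(aryl A)-4-(aryl B)-4-hydroxy-2,3-dimethylbutan-1-one | O=C(c1ccc(O[C@H](C)[C@H](O[Si](C)(C)C(C)(C)C)c2ccc(OC)c(OC)c2)c(OC)c1)[C@@H](C)[C@H](C)[C@@H](O)c1ccc(O[C@@H](C)[C@@H](O[Si](C)(C)C(C)(C)C)c2ccc(OC)c(OC)c2)c(OC)c1 | intermediate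
28 | (3S,4S,5R)-2-(aryl A)-5-(aryl B)-3,4-dimethyltetrahydrofuran-2-ol (both anomers) | OC1(c2ccc(O[C@H](C)[C@H](O[Si](C)(C)C(C)(C)C)c3ccc(OC)c(OC)c3)c(OC)c2)O[C@@H](c2ccc(O[C@@H](C)[C@@H](O[Si](C)(C)C(C)(C)C)c3ccc(OC)c(OC)c3)c(OC)c2)[C@@H](C)[C@@H]1C | intermediate
29 | (3S,4S,5R)-2-(aryl A)-5-(aryl B)-3,4-dimethyl-4,5-dihydro-3H-furan-1-ium hydroxytrifluoroborate | C1(c2ccc(O[C@H](C)[C@H](O[Si](C)(C)C(C)(C)C)c3ccc(OC)c(OC)c3)c(OC)c2)=[O+][C@@H](c2ccc(O[C@@H](C)[C@@H](O[Si](C)(C)C(C)(C)C)c3ccc(OC)c(OC)c3)c(OC)c2)[C@@H](C)[C@@H]1C.O[B-](F)(F)F | intermediate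
30 | (2S,3S,4S,5R)-2-(aryl A)-5-(aryl B)-3,4-dimethyltetrahydrofuran | COc1ccc([C@@H](O[Si](C)(C)C(C)(C)C)[C@@H](C)Oc2ccc([C@H]3O[C@@H](c4ccc(O[C@@H](C)[C@@H](O[Si](C)(C)C(C)(C)C)c5ccc(OC)c(OC)c5)c(OC)c4)[C@@H](C)[C@@H]3C)cc2OC)cc1OC | intermediate
31 | (2S,3S,4S,5R)-2-{4-[(1R,2R)-1-(3,4-dimethoxyphenyl)-1-hydroxypropan-2-yloxy]-3-methoxyphenyl}-5-{4-[(1S,2S)-1-(3,4-dimethoxyphenyl)-1-hydroxypropan-2-yloxy]-3-methoxyphenyl}-3,4-dimethyltetrahydrofuran | COc1ccc([C@@H](O)[C@@H](C)Oc2ccc([C@H]3O[C@@H](c4ccc(O[C@@H](C)[C@@H](O)c5ccc(OC)c(OC)c5)c(OC)c4)[C@@H](C)[C@@H]3C)cc2OC)cc1OC | target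

**Count**

Total step count: 17. Longest linear sequence: 10 steps (steps 6, 7, 8, 9, 10, 13, 14, 15, 16, 17).

**Steps most likely to fail**

Step 16. The oxocarbenium ion may reopen at the C5–O bond to a 4-alkoxybenzyl cation and reclose, which would lose the cis relation at C4/C5. The Lewis acid may also ionise the benzylic silyl ethers of the arms, which would then be lost or over-reduced. The fallback closes the ring with the opposite polarity at C2 and without Lewis acid; it sets out from 27 and comes back at 30. The C5 hydroxyl is silylated through the open tautomer (Et3SiCl, imidazole, DMF) to (2S,3S,4R)-1-(aryl A)-4-(aryl B)-2,3-dimethyl-4-(triethylsilyloxy)butan-1-one F1. The ketone is reduced (NaBH4, MeOH/THF) to (2S,3S,4R)-1-(aryl A)-4-(aryl B)-2,3-dimethyl-4-(triethylsilyloxy)butan-1-ol F2, of which both C1 epimers serve. MsCl/Et3N in CH2Cl2 at −20 °C should then ionise the 4-alkoxybenzylic mesylate, and the C5 silyl ether oxygen should close the ring trans to the C3 methyl with loss of the triethylsilyl group. Under these basic conditions neither C5 nor the arm ethers are activated.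

Step 14. Facial selectivity may be poor, because reagent control has to overcome the Felkin preference of the α-methyl centre, which would give the 4,5-trans lactone. The fallback reverses the roles so that substrate control gives the wanted relation; it sets out from 21 and comes back at 24. The acid chloride is reduced with LiAlH(OtBu)3 (THF, −78 °C) to ethyl (2S,3S)-2,3-dimethyl-4-oxobutanoate F3. Grignard reagent 22 is then added at −78 °C. Felkin–Anh addition of the aryl nucleophile anti to the CH(CH3)CO2Et group should give the 4,5-syn adduct, which is hydroxy ester 24, and this lactonises to 25 as before.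

Step 11. The secondary triflate may undergo E2 elimination, or partial ionisation may erode the inversion at the lactate carbon. The fallback builds the C3–C4 bond by enolate dimerisation; it sets out from 15 and comes back at 23. Oxidative homocoupling of the lithium enolate of 15 (LiN(iPr)2, THF, −78 °C; then CuCl2), with both new centres set by the auxiliary, should give (4R,4'R)-3,3'-[(2S,3S)-2,3-dimethylbutanedioyl]bis(4-benzyloxazolidin-2-one) F4. LiOH/H2O2 then gives (2S,3S)-2,3-dimethylsuccinic acid F5, and acetyl chloride at reflux gives (3S,4S)-3,4-dimethyldihydrofuran-2,5-dione F6. One equivalent of 22 at −78 °C opens this C2-symmetric anhydride to (2S,3S)-4-(aryl B)-2,3-dimethyl-4-oxobutanoic acid F7. Ethylation (EtI, KHCO3, DMF) gives 23.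

**Further compounds**

F1 | step 16 | (2S,3S,4R)-1-(aryl A)-4-(aryl B)-2,3-dimethyl-4-(triethylsilyloxy)butan-1-one | O=C(c1ccc(O[C@H](C)[C@H](O[Si](C)(C)C(C)(C)C)c2ccc(OC)c(OC)c2)c(OC)c1)[C@@H](C)[C@H](C)[C@@H](O[Si](CC)(CC)CC)c1ccc(O[C@@H](C)[C@@H](O[Si](C)(C)C(C)(C)C)c2ccc(OC)c(OC)c2)c(OC)c1
F2 | step 16 | (2S,3S,4R)-1-(aryl A)-4-(aryl B)-2,3-dimethyl-4-(triethylsilyloxy)butan-1-ol (C1 epimers) | OC(c1ccc(O[C@H](C)[C@H](O[Si](C)(C)C(C)(C)C)c2ccc(OC)c(OC)c2)c(OC)c1)[C@@H](C)[C@H](C)[C@@H](O[Si](CC)(CC)CC)c1ccc(O[C@@H](C)[C@@H](O[Si](C)(C)C(C)(C)C)c2ccc(OC)c(OC)c2)c(OC)c1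
F3 | step 14 | ethyl (2S,3S)-2,3-dimethyl-4-oxobutanoate | CCOC(=O)[C@@H](C)[C@H](C)C=O
F4 | step 11 | (4R,4'R)-3,3'-[(2S,3S)-2,3-dimethylbutanedioyl]bis(4-benzyloxazolidin-2-one) | O=C1OC[C@@H](Cc2ccccc2)N1C(=O)[C@@H](C)[C@H](C)C(=O)N1[C@H](Cc2ccccc2)COC1=O
F5 | step 11 | (2S,3S)-2,3-dimethylsuccinic acid | OC(=O)[C@@H](C)[C@H](C)C(=O)O
F6 | step 11 | (3S,4S)-3,4-dimethyldihydrofuran-2,5-dione | O=C1OC(=O)[C@@H](C)[C@@H]1C
F7 | step 11 | (2S,3S)-4-(aryl B)-2,3-dimethyl-4-oxobutanoic acid | OC(=O)[C@@H](C)[C@H](C)C(=O)c1ccc(O[C@@H](C)[C@@H](O[Si](C)(C)C(C)(C)C)c2ccc(OC)c(OC)c2)c(OC)c1
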